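Its constants are those of an exercise; the rest is arithmetic.

This substrate cannot be given one reaction order: it leaves by first-order steps and by a second-order step at once.

    substrate → ring (k1 = 0.0615 s⁻¹, Ea1 = 78.0 kJ mol⁻¹)
    substrate ⇌ dormant form (K2 = 17, k2 = 0.00493 s⁻¹, Ea2 = 98.0 kJ mol⁻¹, ΔH2 = −27.0 kJ mol⁻¹)
    ring → over-reaction product (k3 = 0.0660 s⁻¹, Ea3 = 75.0 kJ mol⁻¹)
    2 substrate → open dimer (k4 = 38.9 L mol⁻¹ s⁻¹, Ea4 = 35.0 kJ mol⁻¹)
    (constants at 50 °C)

the same everywhere: substrate 5.0 mM; time 30 s
- spring: temperature 50 °C
- noon: temperature 65 °C
- dawn: temperature 80 °C

- percentages count the substrate that a species holds: one open dimer counts as two
- for a step with 2 of a species take k times the square, and two of it per event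
- all constants are for 50 °C and move with temperature by the activation energies and enthalpies

- which of these there is most of at the end, counted by the substrate in it, spring (open dimer / ring / over-reaction product / substrate)
- which of these there is most of at the end, counted by the substrate in it, noon (open dimer / ring / over-reaction product / substrate)
- which of these there is most of at the end, counted by the substrate in it, dawn (open dimer / ring / over-reaction product / substrate)
- how much there is at the end of the one of these that leads, in percent of the substrate charged: spring
- how much there is at the end of the one of these that leads, in percent of the substrate charged: noon
- how much there is at the end of the one of these that leads, in percent of the substrate charged: dawn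

So look for the concentration at which the two kinds of loss are equal. First-order loss is the sum of the constants of ring closure and forward dormancy, times c(substrate). Loss to open dimer is twice its constant times c(substrate) squared. They match at c* = 0.854 mM at spring. Divide the charge by c* and you get 5.86. That is D, the substrate lost to open dimer over the substrate lost by first-order steps, taken at the charge.

Now follow the split as c(substrate) falls. I drop the way back from dormant form. At spring its relaxation half-life is 133 s, longer than the run, so the drop is fair there. At dawn the same half-life is 5.57 s, shorter than the run, so at dawn the drop is a rough step. The share ending in open dimer, the selectivity, is then Φ = 1 − ln(1 + D)/D. At spring, Φ is 67.1%.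

Open dimer has the lower activation energy, 35.0 kJ mol⁻¹ against 78.0 kJ mol⁻¹ for ring closure, so D falls with heat. At noon D is 2.80 and Φ is 52.3%. At dawn D is 1.41 and Φ is 37.6%.

Is one number enough? At spring and at noon, Φ exceeds the remainder, so open dimer leads however the rest divides. At dawn it does not, so you need a second step. Ring closure takes 86.9% of that remainder. The ring's half-life at dawn is 0.980 s, far shorter than the run. I therefore commit to over-reaction product at dawn, at 54.2%, a figure that counts the part entering dormant form as held for good, which is the rough step above.

The forecast says open dimer at 67% (64% to 70%) at spring, open dimer at 52% (49% to 55%) at noon, and over-reaction product at 56.5% (53% to 60%) at dawn. Its ground is that “its low activation energy means heating shifts the split toward the ring”. Its dawn figure stands above mine.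

The simulation gives open dimer at 67.0% at spring, open dimer at 52.3% at noon, and over-reaction product at 56.5% at dawn.

The forecast is right on each mark and within each range, so for these flasks heat trades open dimer for over-reaction product. Now take spring with 1.2 mM charged, a quarter of its charge, with time and the rest held. D becomes 1.41, close to dawn's value, and Φ gives 37.5%. That neighbour ends with 37.3% of open dimer. It also holds 14.7% of ring, 6.2% of substrate and 37.6% of over-reaction product.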